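## Retrosynthetic overview

1. The target comes from acetylation of its C2 alcohol. The ten-membered ring is closed last, at C2–C3, by intramolecular addition of an (E)-dienylzinc (from a terminal enyne) to a neopentyl C2 aldehyde.
2. The γ-lactone (C17–C8 bond) comes from an intramolecular Reformatsky reaction of a C7 α-bromopropanoate onto the C8 ketone. C6–Cl/C7–O come from chloride opening of a trans-epoxy ketone, whose enone is made by a Heck union (C5–C6).
3. The C9 carbinol comes from Felkin addition of lithiated methoxyallene to a C9 aldehyde, itself from vinyl conjugate addition (C10, C11) and ozonolysis on a cyclohexenone.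
4. Key step: asymmetric Birch reduction–methylation of a prolinol-ether benzamide of 2-methoxy-5-methylbenzoic acid breaks the arene and sets the quaternary C1; the same carbonyl then controls C14.
5. Ring order: cyclohexane (from the arene), then γ-lactone, then ten-membered carbocycle.

Assumption: (S)-2-(methoxymethyl)pyrrolidine induces the (R) quaternary centre drawn for the Birch product; if the sense is opposite, the commercial (R)-amine is used and nothing else changes.

Locants C1–C20 in the "Why" lines are briarane locants: C1 quaternary carbon, C2–C9 the chain of the ten-membered ring, C10–C14 the cyclohexane, C15/C16/C18/C20 one-carbon branches, C17/C19 lactone carbons.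

## Route

Step 1
Reactants: 1 2-methoxy-5-methylbenzoic acid; 2 (S)-2-(methoxymethyl)pyrrolidine
Product: 4 benzamide (S)-(2-methoxy-5-methylphenyl)[2-(methoxymethyl)pyrrolidin-1-yl]methanone, via acid chloride 3 (not isolated)
Conditions: (COCl)2, cat. DMF, CH2Cl2, 0 °C → rt; then 2, Et3N, CH2Cl2, 0 °C
Reagents that add atoms: none
Why: Amide formation through the acid chloride (Schotten–Baumann-type acylation); the only stereocentre is carried in unchanged from the commercial amine.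

Step 2
Reactants: 4 benzamide
Product: 7 keto amide (2R)-2-{[(2S)-2-(methoxymethyl)pyrrolidin-1-yl]carbonyl}-2,4-dimethylcyclohex-3-en-1-one, via potassium dienolate 5 (not isolated), via enol ether amide 6 (not isolated)
Conditions: K (2.2 equiv), t-BuOH (1 equiv), NH3/THF, −78 °C; piperylene; MeI, −78 °C; then 1 M HCl, MeOH, rt
Reagents that add atoms: iodomethane (CI); water (O)
Why: Schultz asymmetric Birch reduction–alkylation: dissolving-metal reduction breaks the arene to the 1,4-dihydro potassium amide enolate 5, whose potassium is chelated by the CH2OMe arm so that MeI attacks the open face and sets the quaternary C1, and acid then hydrolyses the enol ether to a β,γ-unsaturated ketone that cannot conjugate through the quaternary carbon.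

Step 3
Reactants: 7 keto amide
Product: 9 diol (1S,2S)-2-(hydroxymethyl)-2,4-dimethylcyclohex-3-en-1-ol, via hydroxy amide 8 (not isolated)
Conditions: LiH2N·BH3 (from BH3·NH3 and LiN(iPr)2), THF, 0 → 23 °C; then 2 M HCl; NaOH work-up
Reagents that add atoms: none
Why: Myers lithium amidotrihydroborate reduction: the ketone is reduced first, hydride entering anti to the electron-withdrawing carboxamide (polar Felkin–Anh), which sets C14 cis to the future C2, and the hindered tertiary amide is then reduced to the primary alcohol with release of the auxiliary.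

Step 4
Reactants: 9 diol
Product: 10 silyl ether (1S,2S)-2-{[(tert-butyldimethylsilyl)oxy]methyl}-2,4-dimethylcyclohex-3-en-1-ol
Conditions: TBSCl (1.05 equiv), imidazole, CH2Cl2, 0 °C
Reagents that add atoms: tert-butyldimethylsilyl chloride (CC(C)(C)[Si](C)(C)Cl)
Why: Selective silylation of the primary hydroxyl over the hindered secondary one next to the quaternary carbon; no stereocentre is touched.

Step 5
Reactants: 10 silyl ether
Product: 11 butanoate (1S,2S)-2-{[(tert-butyldimethylsilyl)oxy]methyl}-2,4-dimethylcyclohex-3-en-1-yl butanoate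
Conditions: (PrCO)2O, pyridine, DMAP (cat.), CH2Cl2, rt
Reagents that add atoms: butanoic anhydride (CCCC(=O)OC(=O)CCC)
Why: DMAP-catalysed acyl transfer installs the final C14 butanoate early, where it is the only free hydroxyl.

Step 6
Reactants: 11 butanoate
Product: 12 enone (1S,2S)-2-{[(tert-butyldimethylsilyl)oxy]methyl}-2,4-dimethyl-5-oxocyclohex-3-en-1-yl butanoate
Conditions: CrO3, 3,5-dimethylpyrazole, CH2Cl2, −20 °C
Reagents that add atoms: chromium trioxide (O=[Cr](=O)=O)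
Why: Allylic C–H oxidation with the CrO3–3,5-dimethylpyrazole complex: C12 is the only allylic methylene and the other allyl terminus (C10) is neopentyl, so the enone should form without transposition while silyl ether and ester survive.

Step 7
Reactants: 12 enone
Product: 14 vinyl ketone (1S,2S,3S,4R)-2-{[(tert-butyldimethylsilyl)oxy]methyl}-3-ethenyl-2,4-dimethyl-5-oxocyclohexyl butanoate, via silyl enol ether 13 (not isolated)
Conditions: CH2=CHMgBr, CuBr·SMe2 (20 mol %), TMSCl, THF, −78 → −40 °C; then 1 M HCl, THF, 0 °C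
Reagents that add atoms: vinylmagnesium bromide (C=C[Mg]Br)
Why: TMSCl-accelerated copper-catalysed conjugate addition: vinyl enters C10 anti to the CH2OTBS and butanoyloxy groups that share the lower face (C10 cis to the C1 methyl), and kinetic protonation of silyl enol ether 13 anti to the new vinyl group sets C11 with its methyl cis to C9.

Step 8
Reactants: 14 vinyl ketone
Product: 16 aldehyde (1S,2S,3S,4R)-2-{[(tert-butyldimethylsilyl)oxy]methyl}-3-formyl-2,4-dimethyl-5-oxocyclohexyl butanoate, via ozonide 15 (not isolated)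
Conditions: O3, CH2Cl2, −78 °C; then PPh3, −78 °C → rt
Reagents that add atoms: ozone ([O-][O+]=O)
Why: Ozonolysis with reductive work-up cleaves the only C=C bond to the C9 aldehyde without touching ketone, ester or silyl ether, and the neutral work-up avoids epimerisation at C10.

Step 9
Reactants: 16 aldehyde
Product: 19 acetoxy vinyl ketone (1S,2S,3S,4R)-3-[(1R)-1-acetoxy-2-oxobut-3-en-1-yl]-2-{[(tert-butyldimethylsilyl)oxy]methyl}-2,4-dimethyl-5-oxocyclohexyl butanoate, via lithium alkoxide 17 (not isolated), via allenyl acetate 18 (not isolated)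
Conditions: methoxyallene, n-BuLi, THF, −40 °C; 16, −90 °C; Ac2O, −78 → 0 °C; then 5% aq. H2SO4, THF, 0 °C
Reagents that add atoms: methoxyallene (COC=C=C); acetic anhydride (CC(=O)OC(C)=O); water (O)
Why: 1-Lithio-1-methoxyallene is an acryloyl anion equivalent that adds to the aldehyde (much faster than to the hindered ketone or the esters at −90 °C) under Felkin–Anh control with the quaternary C1 as the large group to give 9R, the alkoxide is acetylated in the flask, and dilute acid hydrolyses the allenyl ether to the vinyl ketone.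

Step 10
Reactants: 20 4-(trimethylsilyl)but-3-yn-2-one
Product: 22 enol triflate 4-(trimethylsilyl)but-1-en-3-yn-2-yl trifluoromethanesulfonate, via potassium enolate 21 (not isolated)
Conditions: KN(SiMe3)2, THF, −78 °C; PhNTf2, −78 → 0 °C; aq. NH4Cl
Reagents that add atoms: N-phenylbis(trifluoromethanesulfonimide) (O=S(=O)(N(c1ccccc1)S(=O)(=O)C(F)(F)F)C(F)(F)F)
Why: Kinetic deprotonation of the methyl ketone and O-sulfonylation of the enolate (enol triflate formation) give the 2-triflyloxy-1,3-enyne that carries C3, C4, C5 and C16.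

Step 11
Reactants: 19 acetoxy vinyl ketone; 22 enol triflate
Product: 23 dienynone (1S,2S,3S,4R)-3-[(1R,3E)-1-acetoxy-5-methylidene-2-oxo-7-(trimethylsilyl)hept-3-en-6-yn-1-yl]-2-{[(tert-butyldimethylsilyl)oxy]methyl}-2,4-dimethyl-5-oxocyclohexyl butanoate
Conditions: Pd(OAc)2 (5 mol %), PPh3, NaHCO3, Bu4NCl, DMF, 25 °C
Reagents that add atoms: none
Why: Heck reaction of a vinyl triflate with an enone forms the C5–C6 bond at the unsubstituted β-carbon and gives the E-enone by syn β-hydride elimination, while NaHCO3 is too weak to eliminate the β-butanoyloxy ketone.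

Step 12
Reactants: 23 dienynone
Product: 24 epoxy ketone (1S,2S,3S,4R)-3-[(1R)-1-acetoxy-2-oxo-2-{(2S,3R)-3-[4-(trimethylsilyl)but-1-en-3-yn-2-yl]oxiran-2-yl}ethyl]-2-{[(tert-butyldimethylsilyl)oxy]methyl}-2,4-dimethyl-5-oxocyclohexyl butanoate
Conditions: La(OiPr)3 (10 mol %), (R)-BINOL, Ph3As=O, TBHP, 4 Å MS, THF, rt
Reagents that add atoms: tert-butyl hydroperoxide (CC(C)(C)OO)
Why: Catalytic asymmetric nucleophilic (Weitz–Scheffer-type) epoxidation attacks only the electron-poor C6=C7 bond of the E-enone and gives the trans-(6R,7S) epoxide under reagent control.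

Step 13
Reactants: 24 epoxy ketone
Product: 25 chlorohydrin (1S,2S,3S,4R)-3-[(1R,3R,4S)-1-acetoxy-4-chloro-3-hydroxy-5-methylidene-2-oxo-7-(trimethylsilyl)hept-6-yn-1-yl]-2-{[(tert-butyldimethylsilyl)oxy]methyl}-2,4-dimethyl-5-oxocyclohexyl butanoate
Conditions: LiCl, AcOH, THF, 0 °C → rt
Reagents that add atoms: lithium chloride ([Li+].[Cl-])
Why: Acid-assisted SN2 opening of the α,β-epoxy ketone by chloride at the β-carbon, which is also allylic, inverts C6 and keeps the C7 oxygen, giving the anti chlorohydrin with the C6 and C7 configurations of the target.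

Step 14
Reactants: 25 chlorohydrin
Product: 26 bromopropanoate (1S,2S,3S,4R)-3-[(1R,3R,4S)-1-acetoxy-3-[(2-bromopropanoyl)oxy]-4-chloro-5-methylidene-2-oxo-7-(trimethylsilyl)hept-6-yn-1-yl]-2-{[(tert-butyldimethylsilyl)oxy]methyl}-2,4-dimethyl-5-oxocyclohexyl butanoate
Conditions: 2-bromopropanoyl bromide, pyridine, CH2Cl2, −40 °C
Reagents that add atoms: 2-bromopropanoyl bromide (CC(Br)C(=O)Br)
Why: O-Acylation of the α-hydroxy ketone at low temperature with the weak base pyridine avoids re-closure to the epoxide and loss of HCl; the bromide-bearing carbon is a mixture of epimers that converge in the next step.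

Step 15
Reactants: 26 bromopropanoate
Product: 28 silylated lactone (1S,2S,3S,4R)-3-[(R)-acetoxy{(2R,3R,4R)-2-[(1S)-1-chloro-2-methylidene-4-(trimethylsilyl)but-3-yn-1-yl]-3-hydroxy-4-methyl-5-oxooxolan-3-yl}methyl]-2-{[(tert-butyldimethylsilyl)oxy]methyl}-2,4-dimethyl-5-oxocyclohexyl butanoate, via samarium enolate 27 (not isolated)
Conditions: SmI2 (2.5 equiv), THF, −78 °C; sat. aq. NH4Cl
Reagents that add atoms: none
Why: Intramolecular SmI2 Reformatsky reaction: the α-bromo ester is reduced faster than the ketones or the allylic chloride, and the trivalent samarium enolate closes onto the C8 ketone through the rotamer that keeps C6 away from the bulky C9 branch, giving the C8 hydroxyl cis to C6 and (from the chelated enolate, and by retro-aldol equilibration) the C17 methyl cis to that hydroxyl.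

Step 16
Reactants: 28 silylated lactone
Product: 30 alkynyl diol (1S,2S,3S,4R)-3-[(R)-acetoxy{(2R,3R,4R)-2-[(1S)-1-chloro-2-methylidenebut-3-yn-1-yl]-3-hydroxy-4-methyl-5-oxooxolan-3-yl}methyl]-2-(hydroxymethyl)-2,4-dimethyl-5-oxocyclohexyl butanoate, via terminal alkyne 29 (not isolated)
Conditions: Bu4NF, AcOH (1:1), THF, 0 °C → rt
Reagents that add atoms: none
Why: Buffered fluoride desilylation removes the alkynyl TMS group first and then the primary TBS ether, and acetic acid keeps the medium non-basic for the esters, the lactone, the chloride and the β-acyloxy ketone.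

Step 17
Reactants: 30 alkynyl diol
Product: 31 alkynyl aldehyde (1S,2R,3S,4R)-3-[(R)-acetoxy{(2R,3R,4R)-2-[(1S)-1-chloro-2-methylidenebut-3-yn-1-yl]-3-hydroxy-4-methyl-5-oxooxolan-3-yl}methyl]-2-formyl-2,4-dimethyl-5-oxocyclohexyl butanoate
Conditions: Dess–Martin periodinane, CH2Cl2, 0 °C → rt
Reagents that add atoms: none
Why: Dess–Martin oxidation of the only oxidisable (primary, neopentyl) alcohol; the tertiary C8 hydroxyl cannot be oxidised and the new aldehyde has no α-hydrogen to epimerise.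

Step 18
Reactants: 31 alkynyl aldehyde
Product: 34 macrocyclic alcohol (2-O-deacetyl target; briarane descriptors 1R,2R,3E,6S,7R,8R,9R,10S,11R,14S,17R), via dienylborane 32 (not isolated), via dienylzinc 33 (not isolated)
Conditions: (c-C6H11)2BH (1.1 equiv), CH2Cl2, 0 °C; then syringe-pump addition to Et2Zn (3 equiv), (+)-DAIB (20 mol %), toluene, 0 °C → rt (2 mM); aq. NH4Cl
Reagents that add atoms: none
Why: Oppolzer-type macrocyclisation (so far used for larger rings, here pushed to a ten-membered ring): dicyclohexylborane adds syn to the terminal alkyne faster than it reduces the aldehyde, boron–zinc exchange gives the (E)-dienylzinc, and its amino-alkoxide-catalysed addition closes C2–C3 with retention of the E geometry and Re-face delivery (in line with the Felkin preference) to give 2R, while the allylic chloride, ketone and esters are inert to organoboron and organozinc species.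

Step 19
Reactants: 34 macrocyclic alcohol
Product: 35 target CNP0283653.2
Conditions: Ac2O, pyridine, DMAP (cat.), CH2Cl2, 0 °C → rt
Reagents that add atoms: acetic anhydride (CC(=O)OC(C)=O)
Why: Selective DMAP-catalysed acetylation of the secondary allylic C2 hydroxyl; the tertiary C8 hydroxyl does not react under these conditions.

## Compound list

1 | 2-methoxy-5-methylbenzoic acid | COc1ccc(C)cc1C(=O)O | starting material
2 | (S)-2-(methoxymethyl)pyrrolidine | COC[C@@H]1CCCN1 | starting material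
3 | acid chloride: 2-methoxy-5-methylbenzoyl chloride | COc1ccc(C)cc1C(Cl)=O | intermediate (not isolated)
4 | benzamide (S)-(2-methoxy-5-methylphenyl)[2-(methoxymethyl)pyrrolidin-1-yl]methanone | COC[C@@H]1CCCN1C(=O)c1cc(C)ccc1OC | intermediate
5 | potassium dienolate: potassium (2-methoxy-5-methylcyclohexa-2,5-dien-1-ylidene)[(2S)-2-(methoxymethyl)pyrrolidin-1-yl]methanolate | COC[C@@H]1CCCN1C(O[K])=C1C=C(C)CC=C1OC | intermediate (not isolated)
6 | enol ether amide [(1R)-2-methoxy-1,5-dimethylcyclohexa-2,5-dien-1-yl][(2S)-2-(methoxymethyl)pyrrolidin-1-yl]methanone | COC[C@@H]1CCCN1C(=O)[C@]1(C)C=C(C)CC=C1OC | intermediate (not isolated)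
7 | keto amide (2R)-2-{[(2S)-2-(methoxymethyl)pyrrolidin-1-yl]carbonyl}-2,4-dimethylcyclohex-3-en-1-one | COC[C@@H]1CCCN1C(=O)[C@]1(C)C=C(C)CCC1=O | intermediate
8 | hydroxy amide [(1R,6S)-6-hydroxy-1,3-dimethylcyclohex-2-en-1-yl][(2S)-2-(methoxymethyl)pyrrolidin-1-yl]methanone | COC[C@@H]1CCCN1C(=O)[C@]1(C)C=C(C)CC[C@@H]1O | intermediate (not isolated)
9 | diol (1S,2S)-2-(hydroxymethyl)-2,4-dimethylcyclohex-3-en-1-ol | OC[C@]1(C)C=C(C)CC[C@@H]1O | intermediate
10 | silyl ether (1S,2S)-2-{[(tert-butyldimethylsilyl)oxy]methyl}-2,4-dimethylcyclohex-3-en-1-ol | CC(C)(C)[Si](C)(C)OC[C@]1(C)C=C(C)CC[C@@H]1O | intermediate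
11 | butanoate (1S,2S)-2-{[(tert-butyldimethylsilyl)oxy]methyl}-2,4-dimethylcyclohex-3-en-1-yl butanoate | CC(C)(C)[Si](C)(C)OC[C@]1(C)C=C(C)CC[C@@H]1OC(=O)CCC | intermediate
12 | enone (1S,2S)-2-{[(tert-butyldimethylsilyl)oxy]methyl}-2,4-dimethyl-5-oxocyclohex-3-en-1-yl butanoate | CC(C)(C)[Si](C)(C)OC[C@]1(C)C=C(C)C(=O)C[C@@H]1OC(=O)CCC | intermediate
13 | silyl enol ether (1S,2S,3R)-2-{[(tert-butyldimethylsilyl)oxy]methyl}-3-ethenyl-2,4-dimethyl-5-[(trimethylsilyl)oxy]cyclohex-4-en-1-yl butanoate | CC(C)(C)[Si](C)(C)OC[C@]1(C)[C@@H](C=C)C(C)=C(O[Si](C)(C)C)C[C@@H]1OC(=O)CCC | intermediate (not isolated)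
14 | vinyl ketone (1S,2S,3S,4R)-2-{[(tert-butyldimethylsilyl)oxy]methyl}-3-ethenyl-2,4-dimethyl-5-oxocyclohexyl butanoate | CC(C)(C)[Si](C)(C)OC[C@]1(C)[C@@H](C=C)[C@@H](C)C(=O)C[C@@H]1OC(=O)CCC | intermediate
15 | ozonide (1S,2S,3S,4R)-2-{[(tert-butyldimethylsilyl)oxy]methyl}-2,4-dimethyl-5-oxo-3-(1,2,4-trioxolan-3-yl)cyclohexyl butanoate | CC(C)(C)[Si](C)(C)OC[C@]1(C)[C@@H](C2OCOO2)[C@@H](C)C(=O)C[C@@H]1OC(=O)CCC | intermediate (not isolated)
16 | aldehyde (1S,2S,3S,4R)-2-{[(tert-butyldimethylsilyl)oxy]methyl}-3-formyl-2,4-dimethyl-5-oxocyclohexyl butanoate | CC(C)(C)[Si](C)(C)OC[C@]1(C)[C@@H](C=O)[C@@H](C)C(=O)C[C@@H]1OC(=O)CCC | intermediate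
17 | lithium alkoxide (1S,2S,3S,4R)-2-{[(tert-butyldimethylsilyl)oxy]methyl}-3-[(1R)-1-(lithiooxy)-2-methoxybuta-2,3-dien-1-yl]-2,4-dimethyl-5-oxocyclohexyl butanoate | CC(C)(C)[Si](C)(C)OC[C@]1(C)[C@@H]([C@@H](O[Li])C(OC)=C=C)[C@@H](C)C(=O)C[C@@H]1OC(=O)CCC | intermediate (not isolated)
18 | allenyl acetate (1S,2S,3S,4R)-3-[(1R)-1-acetoxy-2-methoxybuta-2,3-dien-1-yl]-2-{[(tert-butyldimethylsilyl)oxy]methyl}-2,4-dimethyl-5-oxocyclohexyl butanoate | CC(C)(C)[Si](C)(C)OC[C@]1(C)[C@@H]([C@@H](OC(C)=O)C(OC)=C=C)[C@@H](C)C(=O)C[C@@H]1OC(=O)CCC | intermediate (not isolated)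
19 | acetoxy vinyl ketone (1S,2S,3S,4R)-3-[(1R)-1-acetoxy-2-oxobut-3-en-1-yl]-2-{[(tert-butyldimethylsilyl)oxy]methyl}-2,4-dimethyl-5-oxocyclohexyl butanoate | CC(C)(C)[Si](C)(C)OC[C@]1(C)[C@@H]([C@@H](OC(C)=O)C(=O)C=C)[C@@H](C)C(=O)C[C@@H]1OC(=O)CCC | intermediate
20 | 4-(trimethylsilyl)but-3-yn-2-one | CC(=O)C#C[Si](C)(C)C | starting material
21 | potassium enolate: potassium 4-(trimethylsilyl)but-1-en-3-yn-2-olate | C=C(O[K])C#C[Si](C)(C)C | intermediate (not isolated)
22 | enol triflate 4-(trimethylsilyl)but-1-en-3-yn-2-yl trifluoromethanesulfonate | C=C(OS(=O)(=O)C(F)(F)F)C#C[Si](C)(C)C | intermediate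
23 | dienynone (1S,2S,3S,4R)-3-[(1R,3E)-1-acetoxy-5-methylidene-2-oxo-7-(trimethylsilyl)hept-3-en-6-yn-1-yl]-2-{[(tert-butyldimethylsilyl)oxy]methyl}-2,4-dimethyl-5-oxocyclohexyl butanoate | CC(C)(C)[Si](C)(C)OC[C@]1(C)[C@@H]([C@@H](OC(C)=O)C(=O)/C=C/C(=C)C#C[Si](C)(C)C)[C@@H](C)C(=O)C[C@@H]1OC(=O)CCC | intermediate
24 | epoxy ketone (1S,2S,3S,4R)-3-[(1R)-1-acetoxy-2-oxo-2-{(2S,3R)-3-[4-(trimethylsilyl)but-1-en-3-yn-2-yl]oxiran-2-yl}ethyl]-2-{[(tert-butyldimethylsilyl)oxy]methyl}-2,4-dimethyl-5-oxocyclohexyl butanoate | CC(C)(C)[Si](C)(C)OC[C@]1(C)[C@@H]([C@@H](OC(C)=O)C(=O)[C@H]2O[C@@H]2C(=C)C#C[Si](C)(C)C)[C@@H](C)C(=O)C[C@@H]1OC(=O)CCC | intermediate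
25 | chlorohydrin (1S,2S,3S,4R)-3-[(1R,3R,4S)-1-acetoxy-4-chloro-3-hydroxy-5-methylidene-2-oxo-7-(trimethylsilyl)hept-6-yn-1-yl]-2-{[(tert-butyldimethylsilyl)oxy]methyl}-2,4-dimethyl-5-oxocyclohexyl butanoate | CC(C)(C)[Si](C)(C)OC[C@]1(C)[C@@H]([C@@H](OC(C)=O)C(=O)[C@@H](O)[C@@H](Cl)C(=C)C#C[Si](C)(C)C)[C@@H](C)C(=O)C[C@@H]1OC(=O)CCC | intermediate
26 | bromopropanoate (1S,2S,3S,4R)-3-[(1R,3R,4S)-1-acetoxy-3-[(2-bromopropanoyl)oxy]-4-chloro-5-methylidene-2-oxo-7-(trimethylsilyl)hept-6-yn-1-yl]-2-{[(tert-butyldimethylsilyl)oxy]methyl}-2,4-dimethyl-5-oxocyclohexyl butanoate (bromide epimers) | CC(C)(C)[Si](C)(C)OC[C@]1(C)[C@@H]([C@@H](OC(C)=O)C(=O)[C@@H](OC(=O)C(C)Br)[C@@H](Cl)C(=C)C#C[Si](C)(C)C)[C@@H](C)C(=O)C[C@@H]1OC(=O)CCC | intermediate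
27 | samarium enolate: 26 with the bromopropanoate turned into its diiodosamarium ester enolate | CC(C)(C)[Si](C)(C)OC[C@]1(C)[C@@H]([C@@H](OC(C)=O)C(=O)[C@@H](OC(O[Sm](I)I)=CC)[C@@H](Cl)C(=C)C#C[Si](C)(C)C)[C@@H](C)C(=O)C[C@@H]1OC(=O)CCC | intermediate (not isolated)
28 | silylated lactone (1S,2S,3S,4R)-3-[(R)-acetoxy{(2R,3R,4R)-2-[(1S)-1-chloro-2-methylidene-4-(trimethylsilyl)but-3-yn-1-yl]-3-hydroxy-4-methyl-5-oxooxolan-3-yl}methyl]-2-{[(tert-butyldimethylsilyl)oxy]methyl}-2,4-dimethyl-5-oxocyclohexyl butanoate | CC(C)(C)[Si](C)(C)OC[C@]1(C)[C@@H]([C@@H](OC(C)=O)[C@]2(O)[C@@H](C)C(=O)O[C@H]2[C@@H](Cl)C(=C)C#C[Si](C)(C)C)[C@@H](C)C(=O)C[C@@H]1OC(=O)CCC | intermediate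
29 | terminal alkyne: 28 without the alkynyl TMS group | CC(C)(C)[Si](C)(C)OC[C@]1(C)[C@@H]([C@@H](OC(C)=O)[C@]2(O)[C@@H](C)C(=O)O[C@H]2[C@@H](Cl)C(=C)C#C)[C@@H](C)C(=O)C[C@@H]1OC(=O)CCC | intermediate (not isolated)
30 | alkynyl diol (1S,2S,3S,4R)-3-[(R)-acetoxy{(2R,3R,4R)-2-[(1S)-1-chloro-2-methylidenebut-3-yn-1-yl]-3-hydroxy-4-methyl-5-oxooxolan-3-yl}methyl]-2-(hydroxymethyl)-2,4-dimethyl-5-oxocyclohexyl butanoate | OC[C@]1(C)[C@@H]([C@@H](OC(C)=O)[C@]2(O)[C@@H](C)C(=O)O[C@H]2[C@@H](Cl)C(=C)C#C)[C@@H](C)C(=O)C[C@@H]1OC(=O)CCC | intermediate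
31 | alkynyl aldehyde (1S,2R,3S,4R)-3-[(R)-acetoxy{(2R,3R,4R)-2-[(1S)-1-chloro-2-methylidenebut-3-yn-1-yl]-3-hydroxy-4-methyl-5-oxooxolan-3-yl}methyl]-2-formyl-2,4-dimethyl-5-oxocyclohexyl butanoate | O=C[C@]1(C)[C@@H]([C@@H](OC(C)=O)[C@]2(O)[C@@H](C)C(=O)O[C@H]2[C@@H](Cl)C(=C)C#C)[C@@H](C)C(=O)C[C@@H]1OC(=O)CCC | intermediate
32 | dienylborane: 31 with (E)-CH=CH–B(c-C6H11)2 in place of the ethynyl group | O=C[C@]1(C)[C@@H]([C@@H](OC(C)=O)[C@]2(O)[C@@H](C)C(=O)O[C@H]2[C@@H](Cl)C(=C)/C=C/B(C2CCCCC2)C2CCCCC2)[C@@H](C)C(=O)C[C@@H]1OC(=O)CCC | intermediate (not isolated)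
33 | dienylzinc: 31 with (E)-CH=CH–ZnEt in place of the ethynyl group and the tertiary hydroxyl as its ethylzinc alkoxide | O=C[C@]1(C)[C@@H]([C@@H](OC(C)=O)[C@]2(O[Zn]CC)[C@@H](C)C(=O)O[C@H]2[C@@H](Cl)C(=C)/C=C/[Zn]CC)[C@@H](C)C(=O)C[C@@H]1OC(=O)CCC | intermediate (not isolated)
34 | macrocyclic alcohol: 2-O-deacetyl target, (1R,2R,3E,6S,7R,8R,9R,10S,11R,14S,17R) in briarane numbering | C=C1/C=C/[C@@H](O)[C@]2(C)[C@@H]([C@@H](OC(C)=O)[C@]3(O)[C@@H](C)C(=O)O[C@H]3[C@H]1Cl)[C@@H](C)C(=O)C[C@@H]2OC(=O)CCC | intermediate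
35 | target CNP0283653.2: 2,9-di-O-acetyl-14-O-butanoyl-6-chloro-8-hydroxy-12-oxobriara-3E,5(16)-diene 19,7-lactone, (1R,2R,6S,7R,8R,9R,10S,11R,14S,17R) | C=C1/C=C/[C@@H](OC(C)=O)[C@]2(C)[C@@H]([C@@H](OC(C)=O)[C@]3(O)[C@@H](C)C(=O)O[C@H]3[C@H]1Cl)[C@@H](C)C(=O)C[C@@H]2OC(=O)CCC | target

## Step count and risks

Total steps: 19. Longest linear sequence: 18 (steps 1–9 and 11–19; step 10 makes the side fragment).

**Ring closure 31 → 34.** A ten-membered ring with an E-alkene is well below the ring sizes for which alkenylzinc macrocyclisation is established; oligomers or aldehyde reduction by the borane may win. The fallback sets out from 31 and closes the same bond by metathesis instead. Vinylmagnesium bromide (2.1 equiv, THF, −78 °C) adds to the aldehyde under Felkin control to give the C2 vinyl carbinol F7. Dicyclohexylborane adds to its terminal alkyne to give the dienylborane F8, and acetic acid protonolysis gives the triene F9, which carries a 2-substituted butadiene. Ring-closing metathesis of F9 with the second-generation Grubbs catalyst (CH2Cl2, 40 °C, 1 mM) forms C3=C4 and comes back to the route at 34. The E/Z outcome of that metathesis is not secured.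

**Chloride opening 24 → 25.** Chloride could attack the exocyclic CH2 (SN2') or the free chlorohydrin could re-close or lose HCl. The fallback sets out from 24 and never frees the chlorohydrin. Acryloyl chloride with catalytic Bu4NCl (CH2Cl2, 0 °C) opens the epoxide by O-acylation followed by chloride attack at the allylic C6, giving the chloro acrylate F5. Copper hydride reductive aldol cyclisation (Cu(OAc)2·H2O 5 mol %, rac-BINAP, (Me2SiH)2O, THF, rt) passes through the copper ester enolate F6, which closes onto the C8 ketone and comes back to the route at 28.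

**Conjugate addition 12 → 14.** The β-carbon is flanked by a quaternary centre and an α-methyl group, so the cuprate may be too slow or the facial selectivity poor. The fallback sets out from 12 and uses a Hosomi–Sakurai reaction: allyltrimethylsilane and TiCl4 (CH2Cl2, −78 °C) give the titanium enolate F1, and kinetic protonation on work-up gives the allyl ketone F2. Isomerisation with RuHCl(CO)(PPh3)3 (toluene, 80 °C) moves the double bond to give the (E)-propenyl ketone F3. Ozonolysis through the ozonide F4 with PPh3 work-up comes back to the route at 16.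

## Further compounds

F1 | step 7 | titanium enolate (1S,2S,3S)-2-{[(tert-butyldimethylsilyl)oxy]methyl}-2,4-dimethyl-3-(prop-2-en-1-yl)-5-[(trichlorotitanio)oxy]cyclohex-4-en-1-yl butanoate | CC(C)(C)[Si](C)(C)OC[C@]1(C)[C@@H](CC=C)C(C)=C(O[Ti](Cl)(Cl)Cl)C[C@@H]1OC(=O)CCC
F2 | step 7 | allyl ketone (1S,2S,3S,4R)-2-{[(tert-butyldimethylsilyl)oxy]methyl}-2,4-dimethyl-5-oxo-3-(prop-2-en-1-yl)cyclohexyl butanoate | CC(C)(C)[Si](C)(C)OC[C@]1(C)[C@@H](CC=C)[C@@H](C)C(=O)C[C@@H]1OC(=O)CCC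
F3 | step 7 | (E)-propenyl ketone (1S,2S,3S,4R)-2-{[(tert-butyldimethylsilyl)oxy]methyl}-2,4-dimethyl-5-oxo-3-[(1E)-prop-1-en-1-yl]cyclohexyl butanoate | CC(C)(C)[Si](C)(C)OC[C@]1(C)[C@@H](/C=C/C)[C@@H](C)C(=O)C[C@@H]1OC(=O)CCC
F4 | step 7 | ozonide (1S,2S,3S,4R)-2-{[(tert-butyldimethylsilyl)oxy]methyl}-2,4-dimethyl-3-(5-methyl-1,2,4-trioxolan-3-yl)-5-oxocyclohexyl butanoate | CC(C)(C)[Si](C)(C)OC[C@]1(C)[C@@H](C2OC(C)OO2)[C@@H](C)C(=O)C[C@@H]1OC(=O)CCC
F5 | step 13 | chloro acrylate: 25 with its C7 hydroxyl as the prop-2-enoate ester | CC(C)(C)[Si](C)(C)OC[C@]1(C)[C@@H]([C@@H](OC(C)=O)C(=O)[C@@H](OC(=O)C=C)[C@@H](Cl)C(=C)C#C[Si](C)(C)C)[C@@H](C)C(=O)C[C@@H]1OC(=O)CCC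
F6 | step 13 | copper ester enolate of F5 (ligand omitted) | CC(C)(C)[Si](C)(C)OC[C@]1(C)[C@@H]([C@@H](OC(C)=O)C(=O)[C@@H](OC(O[Cu])=CC)[C@@H](Cl)C(=C)C#C[Si](C)(C)C)[C@@H](C)C(=O)C[C@@H]1OC(=O)CCC
F7 | step 18 | vinyl carbinol: 31 with (1R)-1-hydroxyprop-2-en-1-yl in place of the formyl group | C=C[C@@H](O)[C@]1(C)[C@@H]([C@@H](OC(C)=O)[C@]2(O)[C@@H](C)C(=O)O[C@H]2[C@@H](Cl)C(=C)C#C)[C@@H](C)C(=O)C[C@@H]1OC(=O)CCC
F8 | step 18 | dienylborane: F7 with (E)-CH=CH–B(c-C6H11)2 in place of the ethynyl group | C=C[C@@H](O)[C@]1(C)[C@@H]([C@@H](OC(C)=O)[C@]2(O)[C@@H](C)C(=O)O[C@H]2[C@@H](Cl)C(=C)/C=C/B(C2CCCCC2)C2CCCCC2)[C@@H](C)C(=O)C[C@@H]1OC(=O)CCC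
F9 | step 18 | triene: F7 with ethenyl in place of the ethynyl group | C=C[C@@H](O)[C@]1(C)[C@@H]([C@@H](OC(C)=O)[C@]2(O)[C@@H](C)C(=O)O[C@H]2[C@@H](Cl)C(=C)C=C)[C@@H](C)C(=O)C[C@@H]1OC(=O)CCC
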